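The numbers are made up; the flask was simulated.

The question is where this flask stands at the end of its run: still moving or stopped, and with how much target and isomer of the product.

    starting material + reagent ⇌ target (K1 = 9.8 M⁻¹, k1 = 0.49 M⁻¹ s⁻¹)
    second substrate + reagent ⇌ second product (K2 = 2.4 M⁻¹, k2 = 0.034 M⁻¹ s⁻¹)
    target → over-reaction product (k3 = 8.8 × 10⁻⁵ s⁻¹)
    second substrate ⇌ dormant form (K4 = 1.9, k4 = 0.057 s⁻¹)
    target ⇌ isomer of the product (K5 = 0.66, k5 = 0.12 s⁻¹)
starting material 20 mM; reagent 2.50 equiv; second substrate 0.500 equiv; time 6.0 min
* the state of affairs at 6.0 min: stopped, and by what, or still going (it is still moving / forward and back rates have come level / the reagent has run out first / all of the starting material has reacted)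
* amount of target at 6.0 min, in percent of the starting material charged
* amount of isomer of the product at 6.0 min, in percent of the starting material charged
- the reaction counts as stopped when no species that holds the starting material changes by six tenths of a point or more over the second half of the time
- run time (flask): 6.0 min

The back run of the first step has a half-life of 13.9 s, short against 6.0 min, and target and isomer relax with a half-life of 2.30 s. So this flask should end under thermodynamic control, with target and isomer as one pool. Its measure is the pool constant Kp, the first step's equilibrium constant times one plus the isomer step's, 16.3 M⁻¹: with both steps at balance, pool over starting material equals Kp times the free reagent.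

With the reagent as charged, 50.0 mM, that ratio r is 0.813, so the pool fraction x = r/(1+r) is 44.9 %. The isomer constant splits this into 27.0 % target and 17.8 % isomer.

The weak link is that reagent, since the pool itself takes 8.97 mM of it. The second substrate's draw is left out of this reckoning, the first step's forward use of reagent being 29 times its own at the start. Free reagent of 41.0 mM gives x = 40.0 %, and a second pass with 42.0 mM gives 40.6 %. That means 24.5 % target and 16.1 % isomer. Over-reaction, with a target half-life of 130 min, moves about 0.39 percentage points in the second half of the time, inside the stopping rule, so this reckoning calls the flask stopped at balance.

The forecast says forward and back rates have come level, with 24.1 % target and 15.9 % isomer, its target 0.40 points below the reckoning here, on the ground that the steps “relax within a minute or two”.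

The simulation gives forward and back rates have come level, with 24.1 % target and 15.9 % isomer. This flask reached 95.0 % of its conversion at 6.00 min by 0.977 min, with reagent at 85.7 % of its charge at 0.600 min and 83.1 % at 3.00 min. Over-reaction product in this flask crept from 0.350 % to 0.733 % between 3.00 min and 6.00 min, and the first step's backward turnover in this flask came to 91 % of its forward one. At the end, pool over starting material reads 0.675, and Kp times the reagent then present gives 0.675.

In the neighbour charged with 10.0 equiv of reagent, Kp gives a first x of 76.5 %, then 75.0 %, so 45.2 % target and 29.8 % isomer. That neighbour gives 44.5 % and 29.4 %, with target now ahead of the 24.7 % of starting material.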